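**Plan**

- Retrosynthesis: the side chain is cut at the aryl–vinyl bond (Heck). The dioxane is cut at the benzylic O1–C2 bond, and the oxetane so revealed is cut at C2–C3 and O–CH2 into vanillin acetate and an aryl vinyl ether.
- Enabling feature: the O1–C2H(aryl)–C3H(O-aryl)–CH2OH array (dioxane C2, C3 and the hydroxymethyl carbon) is a ring-opened 2-aryl-3-aryloxyoxetane whose ring oxygen becomes the primary hydroxyl.
- Forward: a regiodefined catechol mono-vinyl ether is made from 5-bromosalicylaldehyde, and the photocycloaddition closes the oxetane. Heck coupling adds the acrylate, then deacetylation and acid open the oxetane and close the benzodioxane ring, before resolution and saponification.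
- Stereochemistry: the photoreaction is not asked for stereocontrol. C2 is set trans to C3 under thermodynamic control at dioxane closure (both oxetane C2 epimers converge). The absolute configuration comes from a lipase kinetic resolution of the racemic trans primary alcohol, and C3 is not touched after it is formed.
- Protecting group: the ring-closing catechol oxygen carries a methoxymethyl group, because a silyl or acyl group can migrate between the two neighbouring oxygens and blur the regiochemistry.

Key step: step 4

Assumption: in step 8 the lipase is taken to acylate the (2S,3S)-alcohol faster, which is to be verified on the first run. Stereoisomer mixtures are written with stereo-undefined SMILES (oxetanes 7, 9, 10, 11), and racemic trans 12 is drawn as its (2R,3R) antipode.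

Step 1
Reactants: 1 5-bromo-2-hydroxybenzaldehyde (5-bromosalicylaldehyde)
Product: 2 5-bromo-2-(methoxymethoxy)benzaldehyde
Conditions: MOMCl (1.5 equiv), i-Pr2NEt (2 equiv), CH2Cl2, 0 °C → rt
Reagents that add atoms: chloromethyl methyl ether, COCCl
Why: O-alkylation of the phenol (MOM ether formation) should proceed cleanly, and the acetal cannot migrate to the neighbouring oxygen once the second phenol is unveiled, so the two catechol oxygens stay differentiated.

Step 2
Reactants: 2 5-bromo-2-(methoxymethoxy)benzaldehyde
Product: 4 5-bromo-2-(methoxymethoxy)phenol, via aryl formate 3 (not isolated)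
Conditions: mCPBA (1.5 equiv), CH2Cl2, rt; aq. Na2S2O3/NaHCO3 wash; then K2CO3 (0.2 equiv), MeOH, 0 °C
Reagents that add atoms: meta-chloroperoxybenzoic acid, O=C(OO)c1cccc(Cl)c1
Why: Baeyer–Villiger (Dakin-type) oxidation, in which the electron-rich ortho-alkoxyaryl group migrates in preference to hydride to give the aryl formate, followed by base-catalysed methanolysis to the phenol meta to bromine.

Step 3
Reactants: 4 5-bromo-2-(methoxymethoxy)phenol
Product: 5 4-bromo-2-(ethenyloxy)-1-(methoxymethoxy)benzene
Conditions: 2,4,6-trivinylcyclotriboroxane·pyridine (0.7 equiv), Cu(OAc)2 (1 equiv), pyridine (10 equiv), CH2Cl2, air, rt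
Reagents that add atoms: 2,4,6-trivinylcyclotriboroxane–pyridine complex, C=CB1OB(C=C)OB(C=C)O1.c1ccncc1
Why: Chan–Lam-type copper(II)-mediated O-vinylation of a phenol with a vinylboroxine runs at room temperature, where the aryl bromide and the acetal should be inert.

Step 4
Reactants: 5 4-bromo-2-(ethenyloxy)-1-(methoxymethoxy)benzene; 6 4-formyl-2-methoxyphenyl acetate (vanillin acetate)
Product: 7 4-{3-[5-bromo-2-(methoxymethoxy)phenoxy]oxetan-2-yl}-2-methoxyphenyl acetate (racemic, cis and trans isomers)
Conditions: hν 350 nm (Pyrex), 6 (2 equiv), degassed benzene, 10–15 °C; chromatography on Et3N-deactivated silica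
Reagents that add atoms: none
Why: Paternò–Büchi reaction: 350 nm light is absorbed only by the aldehyde, which crosses to its triplet, adds through its electrophilic oxygen to the unsubstituted CH2 terminus of the electron-rich vinyl ether and gives a triplet 1,4-biradical (benzylic and α-aryloxy radical) that collapses after spin inversion. The closest known reactions are the photocycloadditions of benzaldehydes to alkyl vinyl ethers, 2,3-dihydrofuran and silyl enol ethers, which give 2-aryl-3-oxy-oxetanes by the same course. The four-membered ring closes in two stages, the O–CH2 bond first and the C2–C3 bond last by radical–radical combination within the biradical. C2 and C3 are created without absolute control and as cis and trans isomers, and no element is asked to control them here, because C2 is re-set in step 7 and the C3 antipodes are parted in step 8. The step needs regioselectivity (3-aryloxy, not the 2-aryloxy acetal), which should follow from the better-stabilised α-aryloxy radical, and chemoselectivity, which should follow from the fast addition of triplet carbonyls to enol ethers compared with hydrogen abstraction from the acetal, the bromoarene being transparent at 350 nm. The acetyl group weakens the donor para to the formyl group so that the reactive n,π* state stays within reach.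

Step 5
Reactants: 7 4-{3-[5-bromo-2-(methoxymethoxy)phenoxy]oxetan-2-yl}-2-methoxyphenyl acetate; 8 methyl prop-2-enoate (methyl acrylate)
Product: 9 methyl (2E)-3-[3-({2-[4-(acetyloxy)-3-methoxyphenyl]oxetan-3-yl}oxy)-4-(methoxymethoxy)phenyl]prop-2-enoate (stereoisomer mixture as in 7)
Conditions: Pd2(dba)3 (2 mol%), [HP(t-Bu)3]BF4 (8 mol%), Cy2NMe (1.5 equiv), 8 (2 equiv), dioxane, 60 °C
Reagents that add atoms: none
Why: Mizoroki–Heck coupling of the unhindered aryl bromide gives the E-cinnamate by syn insertion and syn β-hydride elimination, and it is placed here because oxetane, aryl acetate and acetal tolerate Pd(0) and a hindered amine, whereas the later free para-hydroxybenzyl aryl ether would not tolerate heat and base well.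

Step 6
Reactants: 9 methyl (2E)-3-[3-({2-[4-(acetyloxy)-3-methoxyphenyl]oxetan-3-yl}oxy)-4-(methoxymethoxy)phenyl]prop-2-enoate
Product: 10 methyl (2E)-3-[3-{[2-(4-hydroxy-3-methoxyphenyl)oxetan-3-yl]oxy}-4-(methoxymethoxy)phenyl]prop-2-enoate
Conditions: K2CO3 (0.3 equiv), MeOH, 0 °C; pH 7 buffer quench; used without chromatography
Reagents that add atoms: none
Why: Base-catalysed transesterification removes the aryl acetate at 0 °C, while the methyl cinnamate is degenerate in methanol and the oxetane and acetal are base-stable.

Step 7
Reactants: 10 methyl (2E)-3-[3-{[2-(4-hydroxy-3-methoxyphenyl)oxetan-3-yl]oxy}-4-(methoxymethoxy)phenyl]prop-2-enoate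
Product: 12 methyl (2E)-3-[(2R*,3R*)-2-(4-hydroxy-3-methoxyphenyl)-3-(hydroxymethyl)-2,3-dihydro-1,4-benzodioxin-6-yl]prop-2-enoate (racemic trans), via bisphenol oxetane 11 (not isolated)
Conditions: 4 M HCl in dioxane (5 equiv), MeOH (5 equiv), CH2Cl2 (0.02 M), 0 °C → rt
Reagents that add atoms: none
Why: Acid-mediated acetal cleavage frees the phenol para to the cinnamate, and strain-driven SN1 opening of the 2-(4-hydroxyaryl)oxetane at its benzylic C–O bond gives a quinone-methide-like cation that this phenol captures in a six-membered ring closure; because the benzylic ether ionises reversibly, C2 should settle in the diequatorial trans arrangement from either oxetane epimer while C3 is untouched, and the few equivalents of methanol carry off the methoxymethyl unit as dimethoxymethane.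

Step 8
Reactants: 12 methyl (2E)-3-[(2R*,3R*)-2-(4-hydroxy-3-methoxyphenyl)-3-(hydroxymethyl)-2,3-dihydro-1,4-benzodioxin-6-yl]prop-2-enoate (racemic trans)
Product: 13 methyl (2E)-3-[(2R,3R)-2-(4-hydroxy-3-methoxyphenyl)-3-(hydroxymethyl)-2,3-dihydro-1,4-benzodioxin-6-yl]prop-2-enoate
Conditions: Novozym 435 (immobilised Candida antarctica lipase B), vinyl acetate (3 equiv), MTBE–THF 4:1, 35 °C, stopped just past half conversion (chiral HPLC); silica gel separation from the acetate
Reagents that add atoms: none
Why: Lipase-catalysed kinetic resolution by irreversible transesterification of the primary alcohol with an enol ester should acetylate the (2S,3S)-antipode and leave the (2R,3R)-alcohol, which fixes the absolute configuration; phenols and the cinnamate are not substrates for this enzyme.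

Step 9
Reactants: 13 methyl (2E)-3-[(2R,3R)-2-(4-hydroxy-3-methoxyphenyl)-3-(hydroxymethyl)-2,3-dihydro-1,4-benzodioxin-6-yl]prop-2-enoate
Product: 14 (2E)-3-[(2R,3R)-2-(4-hydroxy-3-methoxyphenyl)-3-(hydroxymethyl)-2,3-dihydro-1,4-benzodioxin-6-yl]prop-2-enoic acid
Conditions: LiOH·H2O (4 equiv), THF–H2O 3:1, argon, 0 °C → rt; then 1 M HCl to pH 3
Reagents that add atoms: lithium hydroxide, [Li+].[OH-]
Why: Saponification of the methyl ester followed by acidification gives the acid; neither stereocentre carries an acidic hydrogen, and a reversible opening at C2 through the quinone methide would re-close to the same trans isomer.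

**Compound list**

1 | 5-bromo-2-hydroxybenzaldehyde | O=Cc1cc(Br)ccc1O | starting material
2 | 5-bromo-2-(methoxymethoxy)benzaldehyde | O=Cc1cc(Br)ccc1OCOC | intermediate
3 | 5-bromo-2-(methoxymethoxy)phenyl formate (formed in situ) | O=COc1cc(Br)ccc1OCOC | intermediate
4 | 5-bromo-2-(methoxymethoxy)phenol | Oc1cc(Br)ccc1OCOC | intermediate
5 | 4-bromo-2-(ethenyloxy)-1-(methoxymethoxy)benzene | C=COc1cc(Br)ccc1OCOC | intermediate
6 | 4-formyl-2-methoxyphenyl acetate (vanillin acetate) | COc1cc(C=O)ccc1OC(C)=O | starting material
7 | 4-{3-[5-bromo-2-(methoxymethoxy)phenoxy]oxetan-2-yl}-2-methoxyphenyl acetate (racemic, cis and trans) | COCOc1ccc(Br)cc1OC1COC1c1ccc(OC(C)=O)c(OC)c1 | intermediate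
8 | methyl prop-2-enoate (methyl acrylate) | C=CC(=O)OC | starting material
9 | methyl (2E)-3-[3-({2-[4-(acetyloxy)-3-methoxyphenyl]oxetan-3-yl}oxy)-4-(methoxymethoxy)phenyl]prop-2-enoate (racemic, cis and trans) | COCOc1ccc(/C=C/C(=O)OC)cc1OC1COC1c1ccc(OC(C)=O)c(OC)c1 | intermediate
10 | methyl (2E)-3-[3-{[2-(4-hydroxy-3-methoxyphenyl)oxetan-3-yl]oxy}-4-(methoxymethoxy)phenyl]prop-2-enoate (racemic, cis and trans) | COCOc1ccc(/C=C/C(=O)OC)cc1OC1COC1c1ccc(O)c(OC)c1 | intermediate
11 | methyl (2E)-3-[4-hydroxy-3-{[2-(4-hydroxy-3-methoxyphenyl)oxetan-3-yl]oxy}phenyl]prop-2-enoate (formed in situ; racemic, cis and trans) | COC(=O)/C=C/c1ccc(O)c(OC2COC2c2ccc(O)c(OC)c2)c1 | intermediate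
12 | methyl (2E)-3-[(2R*,3R*)-2-(4-hydroxy-3-methoxyphenyl)-3-(hydroxymethyl)-2,3-dihydro-1,4-benzodioxin-6-yl]prop-2-enoate (racemic trans; one antipode drawn) | COc1cc([C@H]2Oc3ccc(/C=C/C(=O)OC)cc3O[C@@H]2CO)ccc1O | intermediate
13 | methyl (2E)-3-[(2R,3R)-2-(4-hydroxy-3-methoxyphenyl)-3-(hydroxymethyl)-2,3-dihydro-1,4-benzodioxin-6-yl]prop-2-enoate | COc1cc([C@H]2Oc3ccc(/C=C/C(=O)OC)cc3O[C@@H]2CO)ccc1O | intermediate
14 | (2E)-3-[(2R,3R)-2-(4-hydroxy-3-methoxyphenyl)-3-(hydroxymethyl)-2,3-dihydro-1,4-benzodioxin-6-yl]prop-2-enoic acid | COc1cc([C@H]2Oc3ccc(/C=C/C(=O)O)cc3O[C@@H]2CO)ccc1O | target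

**Step count**

Total: 9 steps. Longest linear sequence: 9 steps (1 → 14); 6 and 8 are purchased.

**Steps most likely to fail**

Step 4. The donor-substituted benzaldehyde triplet has much π,π* character and may add sluggishly, may be quenched by the electron-rich bromo-catechol ring, or may give some of the acetal regioisomer. The fallback gives up the photochemistry and forms the same C2–C3 bond by an aldol reaction; it sets out from 4 and comes back at 12. Phenol 4 is alkylated with ethyl bromoacetate (K2CO3, acetone) to ethyl [5-bromo-2-(methoxymethoxy)phenoxy]acetate F1. Its lithium enolate (LDA, THF, −78 °C) is added to purchased 3-methoxy-4-(methoxymethoxy)benzaldehyde to give ethyl 2-[5-bromo-2-(methoxymethoxy)phenoxy]-3-hydroxy-3-[3-methoxy-4-(methoxymethoxy)phenyl]propanoate F2 as a syn/anti mixture. LiBH4 in THF reduces the ester to 2-[5-bromo-2-(methoxymethoxy)phenoxy]-1-[3-methoxy-4-(methoxymethoxy)phenyl]propane-1,3-diol F3. Heck coupling with 8 under the conditions of step 5 gives methyl (2E)-3-[3-({1,3-dihydroxy-1-[3-methoxy-4-(methoxymethoxy)phenyl]propan-2-yl}oxy)-4-(methoxymethoxy)phenyl]prop-2-enoate F4. The acid conditions of step 7 then remove both acetals, ionise the benzylic alcohol and close the dioxane to 12.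

Step 8. The enzyme may discriminate poorly between antipodes whose stereocentre lies β to the reacting hydroxyl, or may prefer the opposite antipode. The fallback is a physical resolution: preparative chromatography of 12 on a chiral stationary phase (cellulose or amylose carbamate, supercritical CO2/MeOH). It sets out from 12, comes back at 13 and makes no new compound (F0).

Step 7. The benzylic cation may form before the acetal is cleaved and then fragment, or condense with the electron-rich guaiacyl ring or with the released formaldehyde equivalent, instead of being captured by the phenol. The fallback stages the closure through an isolable open-chain ether; it sets out from 10 and comes back at 12. HCl (1.25 M) in methanol at 0 °C → rt solvolyses the oxetane at the benzylic carbon and cleaves the acetal, giving methyl (2E)-3-[4-hydroxy-3-({3-hydroxy-1-(4-hydroxy-3-methoxyphenyl)-1-methoxypropan-2-yl}oxy)phenyl]prop-2-enoate F5. Catalytic camphorsulfonic acid in CH2Cl2 over 5 Å molecular sieves then exchanges the benzylic methoxy group for the ortho phenol and should deliver 12.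

**Further compounds**

F1 | step 4 | ethyl [5-bromo-2-(methoxymethoxy)phenoxy]acetate | CCOC(=O)COc1cc(Br)ccc1OCOC
F2 | step 4 | ethyl 2-[5-bromo-2-(methoxymethoxy)phenoxy]-3-hydroxy-3-[3-methoxy-4-(methoxymethoxy)phenyl]propanoate | CCOC(=O)C(Oc1cc(Br)ccc1OCOC)C(O)c1ccc(OCOC)c(OC)c1
F3 | step 4 | 2-[5-bromo-2-(methoxymethoxy)phenoxy]-1-[3-methoxy-4-(methoxymethoxy)phenyl]propane-1,3-diol | OCC(Oc1cc(Br)ccc1OCOC)C(O)c1ccc(OCOC)c(OC)c1
F4 | step 4 | methyl (2E)-3-[3-({1,3-dihydroxy-1-[3-methoxy-4-(methoxymethoxy)phenyl]propan-2-yl}oxy)-4-(methoxymethoxy)phenyl]prop-2-enoate | COC(=O)/C=C/c1ccc(OCOC)c(OC(CO)C(O)c2ccc(OCOC)c(OC)c2)c1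
F0 | step 8 | none | none
F5 | step 7 | methyl (2E)-3-[4-hydroxy-3-({3-hydroxy-1-(4-hydroxy-3-methoxyphenyl)-1-methoxypropan-2-yl}oxy)phenyl]prop-2-enoate | COC(=O)/C=C/c1ccc(O)c(OC(CO)C(OC)c2ccc(O)c(OC)c2)c1
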